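Numbering (indane): C1 acetyl (carbonyl carbon C1′), C2 angelate, C3, C3a, C4 (=CH2), C5, C6 epoxy ester, C7 isopropyl, C7a. Ring A = C3a–C4–C5–C6–C7–C7a and ring B = C1–C2–C3–C3a–C7a.
Cuts: the ester C–O bonds at C6 and C2 go first, then C1′–CH3 and C1–C2 (ring B), then C3a–C4 (ring A), then C5–C6, C3a=C3 and C7–C7a.
Enabling feature: C4 carries the exocyclic methylene and is bonded to ring-fusion carbon C3a, which lies β to C2 through C3. A C4 vinyl radical tethered through C5–C6–C7–C7a can therefore attack a C3a=C3–C2 enoate and close ring A with its =CH2 already present.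
Forward order: the open C6–C7–C7a–C3a chain is built (Michael, Wittig, Nef, bromoallylation), ring A closes by the radical step, ring B closes by aldol-lactonisation of the two acetic arms, and the two esters go on last.
Stereochemistry: C7/C7a come from an enamine-catalysed Michael addition, C6 from a chiral 2-bromoallylborane and C3a from the chair of the ring A closure. C1/C2 come from a necessarily cis-fused β-lactone, the oxirane from a Sharpless epoxidation and the Z-alkene from angelic acid.

Key step: step 9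

Assumption: the (R,R)-sulfonamide controller of step 7 is taken to deliver the 2-bromoallyl group to the Re face of the C6 aldehyde. This follows a chair model with the aldehyde substituent equatorial and the allyl chain turned away from the nearer sulfonyl group. Both antipodes of the diamine are commercial.

Step 1
Reactants: 1 2-methylpropanal; 2 nitromethane
Product: 3 3-methyl-1-nitrobutan-2-ol (racemic)
Conditions: KOt-Bu (5 mol %), THF/t-BuOH, 0 °C to rt
Reagents that add atoms: none
Why: Base-catalysed Henry reaction of nitromethane with an aliphatic aldehyde; the carbinol centre is destroyed in step 2, so it needs no control.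

Step 2
Reactants: 3 3-methyl-1-nitrobutan-2-ol
Product: 5 (E)-3-methyl-1-nitrobut-1-ene, via mesylate 4 (not isolated)
Conditions: MsCl, Et3N (2.2 equiv), CH2Cl2, 0 °C
Reagents that add atoms: none
Why: Mesylation followed by E1cB elimination of the β-nitro mesylate should give the conjugated nitroalkene, in which the E geometry is strongly favoured.

Step 3
Reactants: 5 (E)-3-methyl-1-nitrobut-1-ene; 6 tert-butyl 4-oxobutanoate
Product: 7 tert-butyl (3S,4S)-3-formyl-5-methyl-4-(nitromethyl)hexanoate
Conditions: (R)-α,α-diphenylprolinol trimethylsilyl ether (10 mol %), 4-nitrophenol (10 mol %), toluene, 0 °C to rt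
Reagents that add atoms: none
Why: Enamine-catalysed asymmetric Michael addition of an aldehyde to a nitroalkene, in which the E-enamine of 6 is shielded on one face by the diphenyl(silyloxy)methyl group of the R catalyst and attacks 5 through the open synclinal transition state, which should set C7a and C7 together as the syn (3S,4S) pair.

Step 4
Reactants: 7 tert-butyl (3S,4S)-3-formyl-5-methyl-4-(nitromethyl)hexanoate; 8 ethyl (triphenylphosphoranylidene)acetate
Product: 9 6-tert-butyl 1-ethyl (2E,4R)-4-[(2S)-3-methyl-1-nitrobutan-2-yl]hex-2-enedioate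
Conditions: CH2Cl2, rt
Reagents that add atoms: none
Why: Wittig olefination with a stabilised ylide is E-selective, and the ylide is too weakly basic to epimerise C7a or deprotonate the nitroalkane (the change of the C7a descriptor from S to R is a priority effect only).

Step 5
Reactants: 9 6-tert-butyl 1-ethyl (2E,4R)-4-[(2S)-3-methyl-1-nitrobutan-2-yl]hex-2-enedioate
Product: 11 6-tert-butyl 1-ethyl (2E,4R)-4-[(2S)-3-methyl-1-oxobutan-2-yl]hex-2-enedioate, via potassium nitronate 10 (not isolated)
Conditions: KOt-Bu (1.0 equiv), THF, 0 °C; then dimethyldioxirane (1.1 equiv, acetone), 0 °C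
Reagents that add atoms: dimethyldioxirane, CC1(C)OO1
Why: Oxidative Nef reaction, in which the nitro group is by far the most acidic site, the dioxirane oxidises the nitronate C=N bond with loss of nitrite, the electron-poor enoate is inert to the oxidant, and the absence of strong acid spares the tert-butyl ester and the C7 centre.

Step 6
Reactants: 12 2,3-dibromoprop-1-ene
Product: 13 (2-bromoprop-2-en-1-yl)tributylstannane
Conditions: Bu3SnH, LiN(i-Pr)2, THF, 0 °C; then 12, −78 °C to rt
Reagents that add atoms: tributyltin hydride, CCCC[SnH](CCCC)CCCC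
Why: SN2 displacement of the allylic bromide by the stannyl anion, with the vinylic C–Br bond left untouched at low temperature.

Step 7
Reactants: 11 6-tert-butyl 1-ethyl (2E,4R)-4-[(2S)-3-methyl-1-oxobutan-2-yl]hex-2-enedioate; 13 (2-bromoprop-2-en-1-yl)tributylstannane
Product: 15 6-tert-butyl 1-ethyl (2E,4R)-4-[(3S,4R)-6-bromo-4-hydroxy-2-methylhept-6-en-3-yl]hex-2-enedioate, via 2-bromoallyl diazaborolidine 14 (not isolated)
Conditions: (R,R)-TsNHCH(Ph)CH(Ph)NHTs, BBr3, CH2Cl2, 0 °C to rt, evaporate; 13, CH2Cl2, 0 °C to rt; 11, −78 °C; pH 7 buffer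
Reagents that add atoms: none
Why: Asymmetric allylboration through a closed chair transition state, in which the C2-symmetric sulfonamide controller should direct the 2-bromoallyl group to the Re face of 11 and set C6 as R by reagent control, while both esters are inert at −78 °C.

Step 8
Reactants: 15 6-tert-butyl 1-ethyl (2E,4R)-4-[(3S,4R)-6-bromo-4-hydroxy-2-methylhept-6-en-3-yl]hex-2-enedioate
Product: 16 6-tert-butyl 1-ethyl (2E,4R)-4-{(3S,4R)-6-bromo-4-[(tert-butyldimethylsilyl)oxy]-2-methylhept-6-en-3-yl}hex-2-enedioate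
Conditions: TBSOTf, 2,6-lutidine, CH2Cl2, −78 to 0 °C
Reagents that add atoms: tert-butyldimethylsilyl trifluoromethanesulfonate, CC(C)(C)[Si](C)(C)OS(=O)(=O)C(F)(F)F
Why: Silylation of a hindered secondary alcohol with the silyl triflate under non-nucleophilic buffering, which also blocks oxa-Michael attack of the C6 hydroxyl on C3a.

Step 9
Reactants: 16 6-tert-butyl 1-ethyl (2E,4R)-4-{(3S,4R)-6-bromo-4-[(tert-butyldimethylsilyl)oxy]-2-methylhept-6-en-3-yl}hex-2-enedioate
Product: 17 tert-butyl 2-[(1R,2S,3R,6R)-3-[(tert-butyldimethylsilyl)oxy]-6-(2-ethoxy-2-oxoethyl)-5-methylidene-2-(propan-2-yl)cyclohexyl]acetate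
Conditions: Bu3SnH (1.3 equiv, syringe pump, 8 h), AIBN (0.2 equiv), benzene (0.01 M), reflux
Reagents that add atoms: none
Why: Bu3Sn• abstracts bromine from 16 to give the σ-type vinyl radical at C4, which adds to C3a, the β-carbon of the enoate, and the α-ester radical formed at C3 takes hydrogen from Bu3SnH to carry the chain. The closest known reaction type is the tin hydride-mediated cyclisation of vinyl radicals onto α,β-unsaturated esters. Ring A closes in the 6-exo-trig mode, and the exocyclic methylene is delivered directly because the radical carbon already bears the =CH2 group. The only new stereocentre, C3a, is controlled by a chair-like transition state in which the C7 isopropyl group, the C7a acetate arm and the acrylate terminus are equatorial and only the C6 silyloxy group is axial, so that H-3a should end anti to H-7a (3aR, trans arms). The step needs ring closure to outrun hydrogen transfer to the vinyl radical (from the stannane, or by 1,5-shift from C7a–H or the isopropyl methine) and needs exo rather than 7-endo attack. This is secured by the electron-poor E-enoate, polarity-matched at its β-carbon to the nucleophilic radical, by the three branched centres that pre-fold the tether, and by the low stationary stannane concentration.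

Step 10
Reactants: 17 tert-butyl 2-[(1R,2S,3R,6R)-3-[(tert-butyldimethylsilyl)oxy]-6-(2-ethoxy-2-oxoethyl)-5-methylidene-2-(propan-2-yl)cyclohexyl]acetate
Product: 18 tert-butyl 2-[(1R,2S,3R,6R)-3-[(tert-butyldimethylsilyl)oxy]-5-methylidene-6-(2-oxoethyl)-2-(propan-2-yl)cyclohexyl]acetate
Conditions: i-Bu2AlH (1.1 equiv), toluene, −78 °C; aq. potassium sodium tartrate
Reagents that add atoms: none
Why: Partial hydride reduction of an ester to the aldehyde, selective because the ethyl ester reacts at −78 °C whereas the bulky tert-butyl ester does not.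

Step 11
Reactants: 18 tert-butyl 2-[(1R,2S,3R,6R)-3-[(tert-butyldimethylsilyl)oxy]-5-methylidene-6-(2-oxoethyl)-2-(propan-2-yl)cyclohexyl]acetate
Product: 20 2-[(1R,2S,3R,6R)-3-[(tert-butyldimethylsilyl)oxy]-5-methylidene-6-(2-oxoethyl)-2-(propan-2-yl)cyclohexyl]acetic acid, via trimethylsilyl ester 19 (not isolated)
Conditions: TMSOTf, 2,6-lutidine, CH2Cl2, 0 °C; then pH 5 aqueous buffer
Reagents that add atoms: none
Why: Silyl triflate-induced cleavage of a tert-butyl ester with loss of isobutene, run under lutidine buffering so that no free strong acid can isomerise the exocyclic alkene or remove the hindered secondary silyl ether.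

Step 12
Reactants: 20 2-[(1R,2S,3R,6R)-3-[(tert-butyldimethylsilyl)oxy]-5-methylidene-6-(2-oxoethyl)-2-(propan-2-yl)cyclohexyl]acetic acid
Product: 21 β-lactone (C1′ to O on C2, cis-fused) of (1R,2S,3aR,6R,7S,7aR)-6-[(tert-butyldimethylsilyl)oxy]-2-hydroxy-4-methylidene-7-(propan-2-yl)octahydro-1H-indene-1-carboxylic acid
Conditions: 2-chloro-1-methylpyridinium iodide (3 equiv), Et3N (4 equiv), MeCN, rt, 20 added by syringe pump (10 h)
Reagents that add atoms: none
Why: Nucleophile-catalysed aldol-lactonisation of an aldehyde acid, in which only the activated acid side can enolise (C1), only the aldehyde can accept (C2), the four-membered lactone can only be cis-fused so that C1′ and the C2 oxygen share one face, and the face of H-7a is expected because the opposite orientation at C1 would nearly eclipse the C7a–C7 bond and press the acyl carbon against the isopropyl group.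

Step 13
Reactants: 21 β-lactone of step 12
Product: 22 (1R,2S,3aR,6R,7S,7aR)-6-[(tert-butyldimethylsilyl)oxy]-2-hydroxy-N-methoxy-N-methyl-4-methylidene-7-(propan-2-yl)octahydro-1H-indene-1-carboxamide
Conditions: MeNH(OMe)·HCl, AlMe3, CH2Cl2, 0 °C to rt
Reagents that add atoms: N,O-dimethylhydroxylamine hydrochloride, CNOC.Cl
Why: Aluminium amide aminolysis of a strained β-lactone by acyl–oxygen cleavage, which breaks no bond to C1 or C2 and therefore keeps both centres.

Step 14
Reactants: 22 N-methoxy-N-methylamide of step 13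
Product: 23 1-[(1R,2S,3aR,6R,7S,7aR)-6-[(tert-butyldimethylsilyl)oxy]-2-hydroxy-4-methylidene-7-(propan-2-yl)octahydro-1H-inden-1-yl]ethan-1-one
Conditions: MeMgBr (3.5 equiv), THF, −20 to 0 °C; aq. NH4Cl
Reagents that add atoms: methylmagnesium bromide, C[Mg]Br
Why: Grignard addition to an N-methoxy-N-methylamide stops at the chelated tetrahedral adduct (the first equivalent is consumed by the hydroxyl), so the methyl ketone appears only on work-up, and C1 keeps what should also be its more stable orientation.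

Step 15
Reactants: 24 angelic acid, (2Z)-2-methylbut-2-enoic acid (two molecules)
Product: 25 angelic anhydride, (2Z)-2-methylbut-2-enoic anhydride
Conditions: DCC (0.5 equiv), CH2Cl2, 0 °C to rt
Reagents that add atoms: none
Why: Carbodiimide dehydration of a carboxylic acid to its symmetrical anhydride, run without a nucleophilic catalyst so that the Z geometry should be kept.

Step 16
Reactants: 23 ketol of step 14; 25 angelic anhydride
Product: 27 (1R,2S,3aR,6R,7S,7aR)-1-acetyl-6-[(tert-butyldimethylsilyl)oxy]-4-methylidene-7-(propan-2-yl)octahydro-1H-inden-2-yl (2Z)-2-methylbut-2-enoate, via lithium alkoxide 26 (not isolated)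
Conditions: LiN(SiMe3)2 (1.0 equiv), THF, −78 °C; 25 (1.5 equiv), −78 to −20 °C; aq. NH4Cl
Reagents that add atoms: none
Why: O-acylation of a preformed lithium alkoxide with the symmetrical anhydride avoids the amine addition–elimination path that turns angelates into tiglates, while one equivalent of base and low temperature should hold the chelated aldolate against retro-aldol cleavage and spare the product from β-elimination.

Step 17
Reactants: 27 silyl ether of step 16
Product: 28 (1R,2S,3aR,6R,7S,7aR)-1-acetyl-6-hydroxy-4-methylidene-7-(propan-2-yl)octahydro-1H-inden-2-yl (2Z)-2-methylbut-2-enoate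
Conditions: HF·pyridine, pyridine/THF, 0 °C to rt
Reagents that add atoms: none
Why: Fluoride-induced silyl ether cleavage under mildly acidic buffering, chosen because a basic fluoride source could expel the β-acyloxy group.

Step 18
Reactants: 24 angelic acid
Product: 29 (2Z)-2-methylbut-2-en-1-ol
Conditions: LiAlH4, Et2O, 0 °C to rt
Reagents that add atoms: none
Why: LiAlH4 reduction of a carboxylic acid to the primary allylic alcohol, which leaves the trisubstituted Z-alkene unchanged.

Step 19
Reactants: 29 (2Z)-2-methylbut-2-en-1-ol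
Product: 30 [(2R,3S)-2,3-dimethyloxiran-2-yl]methanol
Conditions: Ti(Oi-Pr)4 (10 mol %), D-(−)-diethyl tartrate (12 mol %), t-BuOOH, 4 Å MS, CH2Cl2, −20 °C
Reagents that add atoms: tert-butyl hydroperoxide, CC(C)(C)OO
Why: Sharpless asymmetric epoxidation, in which the D-(−)-tartrate complex should deliver oxygen to the alkene face that gives the (2R,3S)-epoxy alcohol and the syn addition keeps the C3 methyl cis to the CH2OH group.

Step 20
Reactants: 30 [(2R,3S)-2,3-dimethyloxiran-2-yl]methanol
Product: 31 (2S,3S)-2,3-dimethyloxirane-2-carboxylic acid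
Conditions: RuCl3 (2 mol %), NaIO4, CCl4/MeCN/H2O, rt
Reagents that add atoms: water, O
Why: Ruthenium-catalysed periodate oxidation of a primary alcohol to the acid tolerates the oxirane, and the change of the C2 descriptor from R to S is a priority effect only.

Step 21
Reactants: 28 alcohol of step 17; 31 (2S,3S)-2,3-dimethyloxirane-2-carboxylic acid
Product: 33 target, (1R,2S,3aR,6R,7S,7aR)-1-acetyl-4-methylidene-2-{[(2Z)-2-methylbut-2-enoyl]oxy}-7-(propan-2-yl)octahydro-1H-inden-6-yl (2S,3S)-2,3-dimethyloxirane-2-carboxylate, via mixed anhydride 32 (not isolated)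
Conditions: 31, 2,4,6-trichlorobenzoyl chloride, Et3N, toluene, rt; then 28, DMAP, toluene, rt
Reagents that add atoms: none
Why: Yamaguchi esterification, in which the mixed anhydride is attacked only at the less hindered oxirane carbonyl, the acid has no α-hydrogen to epimerise, and no bond to C6 is broken, so the axial 6R configuration is kept.

Compound list
1 | 2-methylpropanal | CC(C)C=O | starting material
2 | nitromethane | C[N+](=O)[O-] | starting material
3 | 3-methyl-1-nitrobutan-2-ol (racemic) | CC(C)C(O)C[N+](=O)[O-] | intermediate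
4 | 3-methyl-1-nitrobutan-2-yl methanesulfonate (racemic, not isolated) | CC(C)C(C[N+](=O)[O-])OS(C)(=O)=O | intermediate
5 | (E)-3-methyl-1-nitrobut-1-ene | CC(C)/C=C/[N+](=O)[O-] | intermediate
6 | tert-butyl 4-oxobutanoate | O=CCCC(=O)OC(C)(C)C | starting material
7 | tert-butyl (3S,4S)-3-formyl-5-methyl-4-(nitromethyl)hexanoate | O=[N+]([O-])C[C@@H](C(C)C)[C@@H](C=O)CC(=O)OC(C)(C)C | intermediate
8 | ethyl (triphenylphosphoranylidene)acetate | CCOC(=O)C=P(c1ccccc1)(c1ccccc1)c1ccccc1 | starting material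
9 | 6-tert-butyl 1-ethyl (2E,4R)-4-[(2S)-3-methyl-1-nitrobutan-2-yl]hex-2-enedioate | O=[N+]([O-])C[C@@H](C(C)C)[C@@H](/C=C/C(=O)OCC)CC(=O)OC(C)(C)C | intermediate
10 | potassium nitronate of 9 (not isolated) | [K+].[O-][N+]([O-])=C[C@@H](C(C)C)[C@@H](/C=C/C(=O)OCC)CC(=O)OC(C)(C)C | intermediate
11 | 6-tert-butyl 1-ethyl (2E,4R)-4-[(2S)-3-methyl-1-oxobutan-2-yl]hex-2-enedioate | O=C[C@@H](C(C)C)[C@@H](/C=C/C(=O)OCC)CC(=O)OC(C)(C)C | intermediate
12 | 2,3-dibromoprop-1-ene | C=C(Br)CBr | starting material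
13 | (2-bromoprop-2-en-1-yl)tributylstannane | C=C(Br)C[Sn](CCCC)(CCCC)CCCC | intermediate
14 | (4R,5R)-2-(2-bromoprop-2-en-1-yl)-1,3-bis(4-methylbenzenesulfonyl)-4,5-diphenyl-1,3,2-diazaborolidine (not isolated) | C=C(Br)CB1N(S(=O)(=O)c2ccc(C)cc2)[C@H](c2ccccc2)[C@@H](c2ccccc2)N1S(=O)(=O)c1ccc(C)cc1 | intermediate
15 | 6-tert-butyl 1-ethyl (2E,4R)-4-[(3S,4R)-6-bromo-4-hydroxy-2-methylhept-6-en-3-yl]hex-2-enedioate | C=C(Br)C[C@@H](O)[C@@H](C(C)C)[C@@H](/C=C/C(=O)OCC)CC(=O)OC(C)(C)C | intermediate
16 | 6-tert-butyl 1-ethyl (2E,4R)-4-{(3S,4R)-6-bromo-4-[(tert-butyldimethylsilyl)oxy]-2-methylhept-6-en-3-yl}hex-2-enedioate (radical precursor) | C=C(Br)C[C@@H](O[Si](C)(C)C(C)(C)C)[C@@H](C(C)C)[C@@H](/C=C/C(=O)OCC)CC(=O)OC(C)(C)C | intermediate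
17 | tert-butyl 2-[(1R,2S,3R,6R)-3-[(tert-butyldimethylsilyl)oxy]-6-(2-ethoxy-2-oxoethyl)-5-methylidene-2-(propan-2-yl)cyclohexyl]acetate | C=C1C[C@@H](O[Si](C)(C)C(C)(C)C)[C@@H](C(C)C)[C@H](CC(=O)OC(C)(C)C)[C@H]1CC(=O)OCC | intermediate
18 | tert-butyl 2-[(1R,2S,3R,6R)-3-[(tert-butyldimethylsilyl)oxy]-5-methylidene-6-(2-oxoethyl)-2-(propan-2-yl)cyclohexyl]acetate | C=C1C[C@@H](O[Si](C)(C)C(C)(C)C)[C@@H](C(C)C)[C@H](CC(=O)OC(C)(C)C)[C@H]1CC=O | intermediate
19 | trimethylsilyl ester of 20 (not isolated) | C=C1C[C@@H](O[Si](C)(C)C(C)(C)C)[C@@H](C(C)C)[C@H](CC(=O)O[Si](C)(C)C)[C@H]1CC=O | intermediate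
20 | 2-[(1R,2S,3R,6R)-3-[(tert-butyldimethylsilyl)oxy]-5-methylidene-6-(2-oxoethyl)-2-(propan-2-yl)cyclohexyl]acetic acid | C=C1C[C@@H](O[Si](C)(C)C(C)(C)C)[C@@H](C(C)C)[C@H](CC(=O)O)[C@H]1CC=O | intermediate
21 | cis-fused β-lactone of (1R,2S,3aR,6R,7S,7aR)-6-[(tert-butyldimethylsilyl)oxy]-2-hydroxy-4-methylidene-7-(propan-2-yl)octahydro-1H-indene-1-carboxylic acid | C=C1C[C@@H](O[Si](C)(C)C(C)(C)C)[C@@H](C(C)C)[C@@H]2[C@H]3C(=O)O[C@H]3C[C@@H]12 | intermediate
22 | (1R,2S,3aR,6R,7S,7aR)-6-[(tert-butyldimethylsilyl)oxy]-2-hydroxy-N-methoxy-N-methyl-4-methylidene-7-(propan-2-yl)octahydro-1H-indene-1-carboxamide | C=C1C[C@@H](O[Si](C)(C)C(C)(C)C)[C@@H](C(C)C)[C@@H]2[C@@H](C(=O)N(C)OC)[C@@H](O)C[C@@H]12 | intermediate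
23 | 1-[(1R,2S,3aR,6R,7S,7aR)-6-[(tert-butyldimethylsilyl)oxy]-2-hydroxy-4-methylidene-7-(propan-2-yl)octahydro-1H-inden-1-yl]ethan-1-one | C=C1C[C@@H](O[Si](C)(C)C(C)(C)C)[C@@H](C(C)C)[C@@H]2[C@@H](C(C)=O)[C@@H](O)C[C@@H]12 | intermediate
24 | angelic acid, (2Z)-2-methylbut-2-enoic acid | C/C=C(/C)C(=O)O | starting material
25 | angelic anhydride | C/C=C(/C)C(=O)OC(=O)/C(C)=C\C | intermediate
26 | lithium alkoxide of 23 (not isolated) | C=C1C[C@@H](O[Si](C)(C)C(C)(C)C)[C@@H](C(C)C)[C@@H]2[C@@H](C(C)=O)[C@@H]([O-])C[C@@H]12.[Li+] | intermediate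
27 | (1R,2S,3aR,6R,7S,7aR)-1-acetyl-6-[(tert-butyldimethylsilyl)oxy]-4-methylidene-7-(propan-2-yl)octahydro-1H-inden-2-yl (2Z)-2-methylbut-2-enoate | C=C1C[C@@H](O[Si](C)(C)C(C)(C)C)[C@@H](C(C)C)[C@@H]2[C@@H](C(C)=O)[C@@H](OC(=O)/C(C)=C\C)C[C@@H]12 | intermediate
28 | (1R,2S,3aR,6R,7S,7aR)-1-acetyl-6-hydroxy-4-methylidene-7-(propan-2-yl)octahydro-1H-inden-2-yl (2Z)-2-methylbut-2-enoate | C=C1C[C@@H](O)[C@@H](C(C)C)[C@@H]2[C@@H](C(C)=O)[C@@H](OC(=O)/C(C)=C\C)C[C@@H]12 | intermediate
29 | (2Z)-2-methylbut-2-en-1-ol | C/C=C(/C)CO | intermediate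
30 | [(2R,3S)-2,3-dimethyloxiran-2-yl]methanol | OC[C@@]1(C)O[C@H]1C | intermediate
31 | (2S,3S)-2,3-dimethyloxirane-2-carboxylic acid | OC(=O)[C@@]1(C)O[C@H]1C | intermediate
32 | (2S,3S)-2,3-dimethyloxirane-2-carboxylic 2,4,6-trichlorobenzoic anhydride (not isolated) | O=C(OC(=O)[C@@]1(C)O[C@H]1C)c1c(Cl)cc(Cl)cc1Cl | intermediate
33 | (1R,2S,3aR,6R,7S,7aR)-1-acetyl-4-methylidene-2-{[(2Z)-2-methylbut-2-enoyl]oxy}-7-(propan-2-yl)octahydro-1H-inden-6-yl (2S,3S)-2,3-dimethyloxirane-2-carboxylate | C=C1C[C@@H](OC(=O)[C@@]2(C)O[C@H]2C)[C@@H](C(C)C)[C@@H]2[C@@H](C(C)=O)[C@@H](OC(=O)/C(C)=C\C)C[C@@H]12 | target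

Total step count: 21. Longest linear sequence: 16 (steps 1–5, 7–14, 16, 17, 21).

Steps most likely to fail

Step 9. Hydrogen delivery to the C4 vinyl radical, from the stannane or by a 1,5-shift from C7a–H or the isopropyl methine, may outrun the 6-exo closure. The chair preference that sets C3a may also be eroded. The fallback generates the same C4 radical reversibly, by stannyl radical addition to a terminal alkyne instead of bromine abstraction. It sets out from 11 and comes back at 17.
- Tributyl(prop-2-yn-1-yl)stannane and the bromoborane of step 7 would give the allenyl diazaborolidine F1.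
- F1 would add to 11 at −78 °C to give the homopropargylic alcohol F2.
- TBSOTf and 2,6-lutidine would give its silyl ether F3.
- Bu3SnH and AIBN in dilute refluxing benzene would add Bu3Sn• to the alkyne terminus, and the β-stannylvinyl radical would close onto C3a to give the exocyclic vinylstannane F4.
- Protodestannylation of F4 with TsOH in CH2Cl2 at 0 °C would give 17.

Step 12. Intermolecular acylation of the activated acid may lead to oligomers, and face selection at C1/C2 may be incomplete. The fallback closes ring B at the ester oxidation level and sets C2 by hydride delivery. It sets out from 17 and comes back at 22.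
- Dieckmann condensation (KOt-Bu, THF, 0 °C) would give the β-keto ester F5. The tert-butyl ester can serve only as the enolate partner because its carbonyl is too hindered to be attacked.
- Chelation-controlled reduction with Zn(BH4)2 in Et2O, from the face opposite the C1 ester, would give the cis-β-hydroxy ester F6.
- Aqueous H3PO4 in toluene would cleave the tert-butyl ester to the hydroxy acid F7.
- Carbodiimide coupling of F7 with MeNH(OMe)·HCl would give 22.

Step 21. Slow acylation of the hindered axial C6 hydroxyl may leave time for DMAP and Et3N to expel the C2 angelate by β-elimination or to isomerise it from Z to E. The fallback reverses the order of the two acylations, so that the slow esterification runs while C2 carries a silyl ether, a poor leaving group. It sets out from 23 and comes back at 33.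
- HF·pyridine would give the diol F8.
- TESCl and imidazole would silylate the less hindered C2 hydroxyl selectively to the triethylsilyl ether F9.
- Esterification of F9 with mixed anhydride 32 and DMAP would give the epoxy ester F10.
- HF·pyridine would free the ketol F11.
- Alkoxide acylation of F11 with 25 under the conditions of step 16 would give 33.

Further compounds
F1 | step 9 | (4R,5R)-1,3-bis(4-methylbenzenesulfonyl)-4,5-diphenyl-2-(propa-1,2-dien-1-yl)-1,3,2-diazaborolidine | C=C=CB1N(S(=O)(=O)c2ccc(C)cc2)[C@H](c2ccccc2)[C@@H](c2ccccc2)N1S(=O)(=O)c1ccc(C)cc1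
F2 | step 9 | 6-tert-butyl 1-ethyl (2E,4R)-4-[(3S,4R)-4-hydroxy-2-methylhept-6-yn-3-yl]hex-2-enedioate | C#CC[C@@H](O)[C@@H](C(C)C)[C@@H](/C=C/C(=O)OCC)CC(=O)OC(C)(C)C
F3 | step 9 | 6-tert-butyl 1-ethyl (2E,4R)-4-{(3S,4R)-4-[(tert-butyldimethylsilyl)oxy]-2-methylhept-6-yn-3-yl}hex-2-enedioate | C#CC[C@@H](O[Si](C)(C)C(C)(C)C)[C@@H](C(C)C)[C@@H](/C=C/C(=O)OCC)CC(=O)OC(C)(C)C
F4 | step 9 | tert-butyl 2-[(1R,2S,3R,6R)-3-[(tert-butyldimethylsilyl)oxy]-6-(2-ethoxy-2-oxoethyl)-2-(propan-2-yl)-5-[(tributylstannyl)methylidene]cyclohexyl]acetate (E/Z mixture) | CCCC[Sn](CCCC)(CCCC)C=C1C[C@@H](O[Si](C)(C)C(C)(C)C)[C@@H](C(C)C)[C@H](CC(=O)OC(C)(C)C)[C@H]1CC(=O)OCC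
F5 | step 12 | tert-butyl (1R,3aR,6R,7S,7aR)-6-[(tert-butyldimethylsilyl)oxy]-4-methylidene-2-oxo-7-(propan-2-yl)octahydro-1H-indene-1-carboxylate | C=C1C[C@@H](O[Si](C)(C)C(C)(C)C)[C@@H](C(C)C)[C@@H]2[C@@H](C(=O)OC(C)(C)C)C(=O)C[C@@H]12
F6 | step 12 | tert-butyl (1R,2S,3aR,6R,7S,7aR)-6-[(tert-butyldimethylsilyl)oxy]-2-hydroxy-4-methylidene-7-(propan-2-yl)octahydro-1H-indene-1-carboxylate | C=C1C[C@@H](O[Si](C)(C)C(C)(C)C)[C@@H](C(C)C)[C@@H]2[C@@H](C(=O)OC(C)(C)C)[C@@H](O)C[C@@H]12
F7 | step 12 | (1R,2S,3aR,6R,7S,7aR)-6-[(tert-butyldimethylsilyl)oxy]-2-hydroxy-4-methylidene-7-(propan-2-yl)octahydro-1H-indene-1-carboxylic acid | C=C1C[C@@H](O[Si](C)(C)C(C)(C)C)[C@@H](C(C)C)[C@@H]2[C@@H](C(=O)O)[C@@H](O)C[C@@H]12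
F8 | step 21 | 1-[(1R,2S,3aR,6R,7S,7aR)-2,6-dihydroxy-4-methylidene-7-(propan-2-yl)octahydro-1H-inden-1-yl]ethan-1-one | C=C1C[C@@H](O)[C@@H](C(C)C)[C@@H]2[C@@H](C(C)=O)[C@@H](O)C[C@@H]12
F9 | step 21 | 1-[(1R,2S,3aR,6R,7S,7aR)-6-hydroxy-4-methylidene-7-(propan-2-yl)-2-[(triethylsilyl)oxy]octahydro-1H-inden-1-yl]ethan-1-one | C=C1C[C@@H](O)[C@@H](C(C)C)[C@@H]2[C@@H](C(C)=O)[C@@H](O[Si](CC)(CC)CC)C[C@@H]12
F10 | step 21 | (1R,2S,3aR,6R,7S,7aR)-1-acetyl-4-methylidene-7-(propan-2-yl)-2-[(triethylsilyl)oxy]octahydro-1H-inden-6-yl (2S,3S)-2,3-dimethyloxirane-2-carboxylate | C=C1C[C@@H](OC(=O)[C@@]2(C)O[C@H]2C)[C@@H](C(C)C)[C@@H]2[C@@H](C(C)=O)[C@@H](O[Si](CC)(CC)CC)C[C@@H]12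
F11 | step 21 | (1R,2S,3aR,6R,7S,7aR)-1-acetyl-2-hydroxy-4-methylidene-7-(propan-2-yl)octahydro-1H-inden-6-yl (2S,3S)-2,3-dimethyloxirane-2-carboxylate | C=C1C[C@@H](OC(=O)[C@@]2(C)O[C@H]2C)[C@@H](C(C)C)[C@@H]2[C@@H](C(C)=O)[C@@H](O)C[C@@H]12
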